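## Retrosynthetic overview

1. Enabling feature: in ring B of the target (O1, C2, C3, C4=C5, C6; a 3,6-dihydro-2H-pyran), O1 sits on the allylic C6H2. C6 stands cis to C3 across the endocyclic C4=C5 bond, and C5 carries the C16 chain. Excising C6 leaves O1 on C5, which is a 2,3-dihydrofuran (ring A: O1, C2, C3, C4=C5). Its vinylic C5-O1 bond becomes a carbenoid leaving group once C5 is bound to copper.
2. Key disconnection: C5-C1' (chain), C5-C6 and C6-O1 are made in one flask from ring A, homofarnesyl iodide and formaldehyde. The sequence is 1,2-metallate rearrangement, hydroxymethylation and sulfonate closure. The net result is insertion of CH2 into C5-O1, so the five-membered ring A becomes the six-membered ring B.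
3. The acrylic acid is disconnected to a C2-ethynyl group (Markovnikov hydroxycarbonylation). The alkyne goes back to a C2-CH2OTIPS handle that survives the organometallic step.
4. Ring A and the only stereocentre come from commercial (R)-5-(hydroxymethyl)butyrolactone. The chain comes from (E,E)-farnesyl bromide and thioanisole by one-carbon homologation.
5. Order of rings: ring A is bought as the lactone and turned into the enol ether (steps 3 to 5). Ring B arises from ring A in step 6, and no further ring is formed.

Key step: step 6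

Remark: ring atoms keep the target numbering (O1, C2, C3, C4, C5, C6; C1' is the first chain carbon) in all intermediates. Monomeric formaldehyde is cracked from commercial paraformaldehyde and counted as a purchased compound.

## Route

Step 1
Reactants: 1 (2E,6E)-farnesyl bromide; 2 thioanisole
Product: 4 (3E,7E)-homofarnesyl phenyl sulfide, via (phenylthio)methyllithium 3 (not isolated)
Conditions: 2, n-BuLi, DABCO, THF, 0 °C; then 1, -78 °C to rt
Reagents that add atoms: none
Why: SN2 alkylation of the sulfur-stabilised carbanion 3 at the primary allylic bromide adds the single carbon that separates farnesyl from homofarnesyl and leaves both E olefins untouched.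

Step 2
Reactants: 4 (3E,7E)-homofarnesyl phenyl sulfide
Product: 6 (3E,7E)-homofarnesyl iodide, via methyl(phenyl)sulfonium iodide 5 (not isolated)
Conditions: MeI (excess), NaI, DMF, 75 °C, dark
Reagents that add atoms: methyl iodide CI; sodium iodide [Na+].[I-]
Why: S-methylation gives sulfonium salt 5, whose primary homoallylic carbon is attacked by iodide (SN2 dealkylation, sulfide-to-iodide exchange) with release of thioanisole, and trisubstituted olefins are inert under these conditions.

Step 3
Reactants: 7 (R)-5-(hydroxymethyl)dihydrofuran-2(3H)-one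
Product: 8 (R)-5-[(triisopropylsilyloxy)methyl]dihydrofuran-2(3H)-one
Conditions: TIPSCl, imidazole, DMF, rt
Reagents that add atoms: triisopropylsilyl chloride CC(C)[Si](Cl)(C(C)C)C(C)C
Why: Imidazole-promoted silylation of a primary alcohol, with TIPS chosen because it has no Si-CH3 or aryl C-H bond that t-BuLi could metalate in step 6.

Step 4
Reactants: 8 (R)-5-[(triisopropylsilyloxy)methyl]dihydrofuran-2(3H)-one
Product: 9 (5R)-5-[(triisopropylsilyloxy)methyl]tetrahydrofuran-2-ol (anomer mixture)
Conditions: i-Bu2AlH (1.1 equiv), toluene, -78 °C; aq. potassium sodium tartrate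
Reagents that add atoms: none
Why: Partial hydride reduction of a gamma-lactone stops at the aluminium hemiacetal at low temperature and gives the lactol, whose anomeric configuration is erased in step 5 and whose C2 is not touched.

Step 5
Reactants: 9 (5R)-5-[(triisopropylsilyloxy)methyl]tetrahydrofuran-2-ol
Product: 11 (2R)-2-[(triisopropylsilyloxy)methyl]-2,3-dihydrofuran (ring A), via anomeric mesylate 10 (not isolated)
Conditions: MsCl, Et3N (excess), CH2Cl2, -40 °C to reflux
Reagents that add atoms: none
Why: Anomeric mesylation followed by amine-induced elimination is the standard dehydration of 2-deoxylactols to furanoid glycals and does not involve the stereocentre.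

Step 6
Reactants: 11 (2R)-2-[(triisopropylsilyloxy)methyl]-2,3-dihydrofuran; 6 (3E,7E)-homofarnesyl iodide; 12 formaldehyde
Product: 19 (2R)-5-homofarnesyl-2-[(triisopropylsilyloxy)methyl]-3,6-dihydro-2H-pyran (ring B), via homofarnesyllithium 13 (not isolated), via 5-lithiodihydrofuran 14 (not isolated), via mixed lithium cuprate 15 (not isolated), via ring-opened alkenylcuprate alkoxide 16 (not isolated), via Z-enediolate 17 (not isolated), via allylic sulfonate alkoxide 18 (not isolated)
Conditions: 6, t-BuLi (2.0 equiv), Et2O-pentane, -78 °C; CuBr·SMe2 (1.0 equiv), Me2S-Et2O, -78 to -40 °C; 14 [from 11, t-BuLi (1.1 equiv), THF, -78 to 0 °C], -78 °C to rt; CH2O (1.5 equiv, THF solution), -78 to 0 °C; 2,4,6-i-Pr3C6H2SO2Cl (TrisCl, 1.1 equiv), DMPU, 0 °C to rt; aq. NH4Cl-NH3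
Reagents that add atoms: none
Why: Proposed new method: cuprate 15 holds the homofarnesyl group and an alpha-alkoxyalkenyl (carbenoid) ligand on one copper, so on warming the alkyl group shifts 1,2 from copper to C5 with expulsion of O1 and inversion at the sp2 carbon, which opens ring A and leaves copper cis to C3 in 16. Addition of 16 to formaldehyde with retention gives 17, the bulky TrisCl sulfonylates its primary allylic alkoxide, and the C2 alkoxide of 18 closes ring B by a 6-exo-tet Williamson SN2, so that one CH2 ends up inserted into the former C5-O1 bond while the C16 chain is attached in the same flask. The closest known reaction types are the copper-mediated 1,2-metallate rearrangement of 5-lithio-2,3-dihydrofurans with homoallylic lithium reagents followed by alkylation of the alkenylcuprate with MeI, the addition of lithium alkenylcuprates to aldehydes, and the one-pot monosulfonylation and cyclisation of diol dialkoxides; what is new is their merger into a net five-to-six ring expansion. No stereocentre is created: C2 is a spectator because its C-O bond is never broken, and the cis relation of C3 and C6 across C4=C5 that closure requires follows from the stereospecific inversion then retention sequence. The step needs (a) migration of the alkyl ligand only, secured because the only other carbon ligand on copper is the carbenoid itself, (b) no allylic electrophile while organocopper is still present, secured by adding TrisCl only after formaldehyde has consumed 16, and (c) primary over secondary O-sulfonylation, secured by the size of TrisCl and by the CH2OTIPS group that flanks the secondary alkoxide and also holds the silyl group on its preferred primary oxygen.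

Step 7
Reactants: 19 (2R)-5-homofarnesyl-2-[(triisopropylsilyloxy)methyl]-3,6-dihydro-2H-pyran
Product: 20 [(2R)-5-homofarnesyl-3,6-dihydro-2H-pyran-2-yl]methanol
Conditions: Bu4NF, THF, 0 °C to rt
Reagents that add atoms: none
Why: Fluoride-induced desilylation driven by the Si-F bond, which affects neither the allylic ether nor the polyene.

Step 8
Reactants: 20 [(2R)-5-homofarnesyl-3,6-dihydro-2H-pyran-2-yl]methanol
Product: 21 (2R)-5-homofarnesyl-3,6-dihydro-2H-pyran-2-carbaldehyde
Conditions: PhI(OAc)2, TEMPO (2,2,6,6-tetramethylpiperidine-1-oxyl, 10 mol %), CH2Cl2, rt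
Reagents that add atoms: none
Why: Oxoammonium (TEMPO) oxidation of a primary alcohol stops at the aldehyde under anhydrous and only weakly acidic conditions, tolerates trisubstituted olefins and should not epimerise the alpha-alkoxy centre.

Step 9
Reactants: 21 (2R)-5-homofarnesyl-3,6-dihydro-2H-pyran-2-carbaldehyde
Product: 22 (2R)-2-ethynyl-5-homofarnesyl-3,6-dihydro-2H-pyran
Conditions: dimethyl (1-diazo-2-oxopropyl)phosphonate, K2CO3, MeOH, 0 °C to rt
Reagents that add atoms: dimethyl (1-diazo-2-oxopropyl)phosphonate COP(=O)(OC)C(=[N+]=[N-])C(C)=O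
Why: Ohira-Bestmann variant of the Seyferth-Gilbert homologation, in which the crude aldehyde meets the preformed diazophosphonate anion under mild carbonate conditions so that C2 should keep its configuration.

Step 10
Reactants: 22 (2R)-2-ethynyl-5-homofarnesyl-3,6-dihydro-2H-pyran
Product: 23 target acid, 2-[(2R)-5-homofarnesyl-3,6-dihydro-2H-pyran-2-yl]acrylic acid
Conditions: Pd(OAc)2 (1 mol %), 2-PyPPh2 (30 mol %), MeSO3H (20 mol %), CO (30 bar), THF-H2O, 50 °C
Reagents that add atoms: carbon monoxide [C-]#[O+]; water O
Why: Reppe-type Markovnikov hydroxycarbonylation of a terminal alkyne with the palladium/pyridylphosphine/acid system places CO2H on the internal alkyne carbon and gives the 2-substituted acrylic acid directly, only the alkyne inserts while the trisubstituted olefins stay out, and C2 is not touched.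

## Compound list

1 | (2E,6E)-farnesyl bromide | BrC/C=C(\C)CC/C=C(\C)CCC=C(C)C | starting material
2 | thioanisole | CSc1ccccc1 | starting material
3 | (phenylthio)methyllithium | [Li]CSc1ccccc1 | intermediate
4 | (3E,7E)-homofarnesyl phenyl sulfide | c1ccccc1SCC/C=C(\C)CC/C=C(\C)CCC=C(C)C | intermediate
5 | (3E,7E)-homofarnesyl(methyl)(phenyl)sulfonium iodide | C[S+](c1ccccc1)CC/C=C(\C)CC/C=C(\C)CCC=C(C)C.[I-] | intermediate
6 | (3E,7E)-homofarnesyl iodide (1-iodo-4,8,12-trimethyltrideca-3,7,11-triene) | ICC/C=C(\C)CC/C=C(\C)CCC=C(C)C | intermediate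
7 | (R)-5-(hydroxymethyl)dihydrofuran-2(3H)-one | OC[C@H]1CCC(=O)O1 | starting material
8 | (R)-5-[(triisopropylsilyloxy)methyl]dihydrofuran-2(3H)-one | CC(C)[Si](C(C)C)(C(C)C)OC[C@H]1CCC(=O)O1 | intermediate
9 | (5R)-5-[(triisopropylsilyloxy)methyl]tetrahydrofuran-2-ol, anomer mixture | CC(C)[Si](C(C)C)(C(C)C)OC[C@H]1CCC(O)O1 | intermediate
10 | anomeric mesylate of 9 | CC(C)[Si](C(C)C)(C(C)C)OC[C@H]1CCC(OS(C)(=O)=O)O1 | intermediate
11 | (2R)-2-[(triisopropylsilyloxy)methyl]-2,3-dihydrofuran | CC(C)[Si](C(C)C)(C(C)C)OC[C@H]1CC=CO1 | intermediate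
12 | formaldehyde (monomer from paraformaldehyde) | C=O | starting material
13 | (3E,7E)-homofarnesyllithium | [Li]CC/C=C(\C)CC/C=C(\C)CCC=C(C)C | intermediate
14 | (2R)-5-lithio-2-[(triisopropylsilyloxy)methyl]-2,3-dihydrofuran | CC(C)[Si](C(C)C)(C(C)C)OC[C@H]1CC=C([Li])O1 | intermediate
15 | lithium (homofarnesyl)(dihydrofuran-5-yl)cuprate | CC(C)[Si](C(C)C)(C(C)C)OC[C@H]1CC=C([Cu-]CC/C=C(\C)CC/C=C(\C)CCC=C(C)C)O1.[Li+] | intermediate
16 | lithium alkoxide of the ring-opened alkenylcopper, copper cis to C3 (alkoxy(alkenyl)cuprate) | CC(C)[Si](C(C)C)(C(C)C)OC[C@H]([O-])C/C=C(\[Cu])CC/C=C(\C)CC/C=C(\C)CCC=C(C)C.[Li+] | intermediate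
17 | (R,Z)-2-homofarnesyl-6-(triisopropylsilyloxy)hex-2-ene-1,5-diolate (Li, Cu) | CC(C)[Si](C(C)C)(C(C)C)OC[C@H]([O-])C/C=C(\C[O-])CC/C=C(\C)CC/C=C(\C)CCC=C(C)C.[Li+].[Cu+] | intermediate
18 | lithium C2-alkoxide bearing the primary allylic 2,4,6-triisopropylbenzenesulfonate | CC(C)[Si](C(C)C)(C(C)C)OC[C@H]([O-])C/C=C(\COS(=O)(=O)c1c(C(C)C)cc(C(C)C)cc1C(C)C)CC/C=C(\C)CC/C=C(\C)CCC=C(C)C.[Li+] | intermediate
19 | (2R)-5-homofarnesyl-2-[(triisopropylsilyloxy)methyl]-3,6-dihydro-2H-pyran | CC(C)[Si](C(C)C)(C(C)C)OC[C@H]1CC=C(CC/C=C(\C)CC/C=C(\C)CCC=C(C)C)CO1 | intermediate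
20 | [(2R)-5-homofarnesyl-3,6-dihydro-2H-pyran-2-yl]methanol | OC[C@H]1CC=C(CC/C=C(\C)CC/C=C(\C)CCC=C(C)C)CO1 | intermediate
21 | (2R)-5-homofarnesyl-3,6-dihydro-2H-pyran-2-carbaldehyde | O=C[C@H]1CC=C(CC/C=C(\C)CC/C=C(\C)CCC=C(C)C)CO1 | intermediate
22 | (2R)-2-ethynyl-5-homofarnesyl-3,6-dihydro-2H-pyran | C#C[C@H]1CC=C(CC/C=C(\C)CC/C=C(\C)CCC=C(C)C)CO1 | intermediate
23 | 2-[(2R)-5-((3E,7E)-4,8,12-trimethyltrideca-3,7,11-trienyl)-3,6-dihydro-2H-pyran-2-yl]acrylic acid | C=C(C(=O)O)[C@H]1CC=C(CC/C=C(\C)CC/C=C(\C)CCC=C(C)C)CO1 | target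

## Step count and risks

Total step count: 10. Longest linear sequence: 8 (steps 3 to 10, from lactone 7). Steps 1 and 2 form the convergent chain branch.

**1. Step 6 (bears the label).**
- What may go wrong:
  - Transfer of the alkenyl ligand from the alkoxide-ligated cuprate to formaldehyde may be sluggish, so that the alkenylcopper is merely protonated on work-up.
  - Hemiformal alkoxides may consume the sulfonyl chloride.
  - The secondary alkoxide may be sulfonylated and then close with inversion at C2, which erodes enantiomeric purity.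
  - The silyl group may migrate onto the C2 alkoxide.
- Fallback: known chemistry, with ring B built by carbonylation instead of methylene insertion. It sets out from 16, generated as in step 6.
  - Quenching 16 with I2 gives the (R,Z)-alkenyl iodide alcohol F1.
  - Carbonylative lactonisation with zerovalent palladium [Pd(PPh3)4, CO (1 atm), Et3N, THF, 60 °C] gives the 5,6-dihydro-2H-pyran-2-one F2.
  - Reduction with i-Bu2AlH (3 equiv, CH2Cl2, -78 to 0 °C) gives the (R,Z)-enediol F3.
  - Mitsunobu cyclodehydration (PPh3, DIAD, THF), which activates the primary allylic hydroxyl, comes back to the route at 19.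

**2. Step 10.**
- What may go wrong:
  - Branched regioselectivity may be lost next to the secondary propargylic ether carbon.
  - The buffered acid may isomerise or cyclise the polyene.
  - Palladium may ionise the allylic ring ether.
- Fallback: hydrometalation and carboxylation instead of carbonylation. It sets out from 22.
  - Alpha-selective hydroalumination [NiCl2(dppp) (3 mol %), i-Bu2AlH, THF, rt] followed by N-iodosuccinimide gives the 2-iodoalkene F4.
  - Iodine-lithium exchange (t-BuLi, 2 equiv, Et2O, -78 °C), CO2 and a mildly acidic work-up come back to the route at 23.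

**3. Step 5.**
- What may go wrong:
  - Elimination of the anomeric sulfonate may be incomplete.
  - The enol ether may be hydrated or oligomerised by acid during isolation.
  - The t-BuLi deprotonation that follows in step 6 may be inefficient.
- Fallback: C5 is metalated through the lactone enolate, with no lactol and no deprotonation of an enol ether. It sets out from 8.
  - KN(SiMe3)2 and (PhO)2P(O)Cl (THF-DMPU, -78 °C) give the ketene acetal phosphate F5.
  - Me3SnSnMe3, Pd(PPh3)4 and LiCl (THF, reflux) give the 5-stannyl dihydrofuran F6.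
  - Tin-lithium exchange (MeLi, THF, -78 °C) comes back to the route at 14, inside step 6.

## Further compounds

F1 | step 6 | (R,Z)-alkenyl iodide alcohol (iodine cis to C3) | CC(C)[Si](C(C)C)(C(C)C)OC[C@H](O)C/C=C(\I)CC/C=C(\C)CC/C=C(\C)CCC=C(C)C
F2 | step 6 | (6R)-3-homofarnesyl-6-[(triisopropylsilyloxy)methyl]-5,6-dihydro-2H-pyran-2-one | CC(C)[Si](C(C)C)(C(C)C)OC[C@H]1CC=C(CC/C=C(\C)CC/C=C(\C)CCC=C(C)C)C(=O)O1
F3 | step 6 | (R,Z)-2-homofarnesyl-6-(triisopropylsilyloxy)hex-2-ene-1,5-diol | CC(C)[Si](C(C)C)(C(C)C)OC[C@H](O)C/C=C(\CO)CC/C=C(\C)CC/C=C(\C)CCC=C(C)C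
F4 | step 10 | (2R)-5-homofarnesyl-2-(1-iodovinyl)-3,6-dihydro-2H-pyran | C=C(I)[C@H]1CC=C(CC/C=C(\C)CC/C=C(\C)CCC=C(C)C)CO1
F5 | step 5 | (2R)-2-[(triisopropylsilyloxy)methyl]-2,3-dihydrofuran-5-yl diphenyl phosphate | CC(C)[Si](C(C)C)(C(C)C)OC[C@H]1CC=C(OP(=O)(Oc2ccccc2)Oc2ccccc2)O1
F6 | step 5 | (2R)-2-[(triisopropylsilyloxy)methyl]-5-(trimethylstannyl)-2,3-dihydrofuran | CC(C)[Si](C(C)C)(C(C)C)OC[C@H]1CC=C([Sn](C)(C)C)O1
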